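A link cannot form without a second end group, and in this flask second end groups are also lost by two other steps, so equal charges cannot link every first end group.

first end groups 10 mM; second end groups 10.0 mM; time 15 h

    second end groups → decomposed reagent (k1 = 7.29 × 10⁻⁴ /s)
    first end groups + second end groups → links (k2 = 0.352 /M/s)
    2 second end groups → homo dimer (k3 = 0.0346 /M/s)

- at 15 h, what has stopped the reaction, if anything has (the second end groups has run out first / it is still moving / all of the first end groups has reacted)
- conversion of first end groups at 15 h
- amount of links at 15 h, in percent of the first end groups charged

- a doubled species enters its step squared and goes two at a time
- the reaction counts as stopped when no species that holds the first end groups changes by six tenths of a point or more over the second half of the time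
- run time (flask): 15 h

In the first instants linking is fast. With the other concentrations as charged, first end groups have a half-life of 0.055 h by that step, and at the start it takes second end groups 4.8 times as fast as decomposition does, while homo dimer formation takes 0.949 of what decomposition takes.

Through the middle, linking slows with the first end groups, so each new link costs more second end groups, the limiting reagent here. I therefore write their balance. Homo dimer formation goes with the square; if second end groups fall roughly exponentially, their self-weighted mean is 5.00 mM, which makes that step act like a decomposition with constant k3 times the charge. I call the wasting level the concentration of first end groups at which linking and both losses take second end groups equally, (k1 + k3 × charge)/k2, here 3.05 mM. Each link then costs one second end group plus the wasting level divided by the first end groups present.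

Summed to the end, equal charges give: first end groups left = wasting level × ln(charge/left). Trying 3.33 mM left, a third of the charge, the right side gives 3.36 mM, which nearly closes it. So I commit to a conversion of about 66.4%, with links equal to it. Decomposition's half-life of 0.26 h is short against 15 h, so I expect the second end groups to run out first.

The forecast says the second end groups has run out first, with conversion 67.5% and links 67.5%, a figure 1.1 percentage points above mine: the competition “leaves about a third of the first end groups unreacted”.

The simulation gives the second end groups has run out first, conversion 67.5% and links 67.5%, with 0% of the second end groups left. In this flask the wasting level applied to what remains gives 3.43 mM of losses, against 3.25 mM counted from decomposed reagent and homo dimer. The neighbour flask with 17 mM of first end groups keeps the same 3.05 mM; there, left = charge difference + wasting level × ln(charge/left), solved by substitution, gives 8.98 mM, so links of 47.2%. That neighbour flask gives 47.6%.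

All constants were set for the occasion; the flask was simulated.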